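**Plan**

1. Retrosynthesis: the lactone ring (O1, C2, C3, C4, C4a, C8a) is opened at O1–C2 and C3=C4, leading back to a 2,6-dihydroxy-4-alkoxybenzaldehyde and Ph3P=C=C=O; then the aryl ether O–C1′ is cut, then C7′–C8′ (side chain numbered C1′ at OCH2 to C11′ at the tertiary carbinol carbon).
2. Enabling feature: O1 and the C5 hydroxyl are the two oxygens ortho to the formyl carbon (future C4) of a benzaldehyde that has a mirror plane through CHO and the C7–O bond, so closure of the ring O1, C2, C3, C4, C4a, C8a onto either oxygen gives the same 5-hydroxy-7-alkoxycoumarin.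
3. Forward: a C1′–C7′ (E)-alkenyl iodide from geraniol (steps 1–6) and a C8′–C11′ triflate from a tartrate (steps 7–9) are joined at C7′–C8′ (step 10); the chain is attached to O-4 of 2,4,6-trihydroxybenzaldehyde (step 12), the only ring formed, the pyranone, closes in step 13, and acid deprotection ends the route.
4. Stereochemistry: C9′ (R) and C10′ (S) are the two carbinol carbons of D-tartaric acid, bought as its (4S,5S) acetonide dimethyl ester, and their C–O bonds are never broken; C2′=C3′ (E) is that of geraniol; C6′=C7′ (E) comes from syn hydrozirconation–iodination and is retained in the coupling.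
5. Remark: oxirane 3 and diol 4 are racemic at a carbon that is excised in step 3, so no descriptor is given for it.

Key step: step 13

**Route**

Step 1
Reactants: 1 geraniol, (2E)-3,7-dimethylocta-2,6-dien-1-ol
Product: 2 geranyl 4-methoxybenzyl (PMB) ether
Conditions: NaH, PMBCl, Bu4NI (cat.), THF/DMF, 0 °C to rt
Reagents that add atoms: 4-methoxybenzyl chloride, COc1ccc(CCl)cc1
Why: Williamson ether synthesis: the sodium alkoxide of the primary allylic alcohol should displace chloride from the benzylic halide, giving an ether that tolerates organolithium and organozirconium reagents and can later be removed oxidatively.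

Step 2
Reactants: 2 geranyl PMB ether
Product: 3 6,7-epoxide of 2 (2,2-dimethyloxirane terminus, racemic)
Conditions: mCPBA (1.0 equiv), CH2Cl2, −20 to 0 °C
Reagents that add atoms: 3-chloroperoxybenzoic acid, OOC(=O)c1cccc(Cl)c1
Why: Prilezhaev epoxidation with one equivalent of peracid at low temperature should select the electron-rich terminal trisubstituted alkene over the C2′=C3′ alkene, which is deactivated by the allylic oxygen; the oxirane stereocentre forms as a racemate and is excised in step 3.

Step 3
Reactants: 3 epoxide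
Product: 5 (4E)-6-[(4-methoxybenzyl)oxy]-4-methylhex-4-enal, via vicinal diol 4 (not isolated)
Conditions: H5IO6, THF/H2O, 0 °C
Reagents that add atoms: none
Why: Periodic acid should hydrolyse the oxirane (water entering at the tertiary carbon) and cleave the resulting glycol (Malaprade glycol cleavage), so the aldehyde oxygen of 5 is the former oxirane oxygen and the three-carbon terminus leaves as acetone, with the PMB ether and the C2′=C3′ alkene untouched.

Step 4
Reactants: 5 aldehyde
Product: 6 PMB ether of (2E)-3-methylhept-2-en-6-yn-1-ol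
Conditions: dimethyl (1-diazo-2-oxopropyl)phosphonate, K2CO3, MeOH, 0 °C to rt
Reagents that add atoms: dimethyl (1-diazo-2-oxopropyl)phosphonate, COP(=O)(OC)C(=[N+]=[N-])C(C)=O
Why: Ohira–Bestmann (Seyferth–Gilbert) homologation: the diazomethylphosphonate anion released by methanolysis of the reagent adds to the enolisable aldehyde under mild carbonate conditions and, after loss of phosphate and N2, the alkylidene carbene rearranges to the terminal alkyne, adding C7′.

Step 5
Reactants: 6 terminal alkyne
Product: 8 PMB ether of (2E)-3-methyloct-2-en-6-yn-1-ol, via lithium acetylide 7 (not isolated)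
Conditions: n-BuLi, THF, −78 °C; then MeI, −78 °C to rt
Reagents that add atoms: iodomethane, CI
Why: Alkyne alkylation: the terminal alkyne C–H is by far the most acidic site, and the lithium acetylide should be methylated by SN2 attack on MeI, which supplies the methyl group on C7′.

Step 6
Reactants: 8 methyl alkyne
Product: 10 PMB ether of (2E,6E)-7-iodo-3-methylocta-2,6-dien-1-ol, via alkenylzirconocene chloride 9 (not isolated)
Conditions: Cp2Zr(H)Cl (2.2 equiv), THF, 50 °C; then I2, THF, 0 °C
Reagents that add atoms: iodine, II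
Why: Hydrozirconation–iodination: Cp2Zr(H)Cl adds H and Zr syn across the alkyne and, in excess at 50 °C, equilibrates zirconium to the less hindered carbon next to methyl, so iodinolysis with retention should give the (6E)-alkenyl iodide, while the trisubstituted C2′=C3′ alkene is hydrozirconated far more slowly.

Step 7
Reactants: 11 dimethyl (4S,5S)-2,2-dimethyl-1,3-dioxolane-4,5-dicarboxylate (acetonide of dimethyl D-tartrate)
Product: 13 methyl (4S,5R)-5-(hydroxymethyl)-2,2-dimethyl-1,3-dioxolane-4-carboxylate, via formyl ester 12 (not isolated)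
Conditions: NaBH4 (limiting, about 0.6 equiv), MeOH, 0 °C
Reagents that add atoms: none
Why: Borohydride reduction of an activated α-alkoxy ester: with hydride limiting at 0 °C the homotopic esters of the C2-symmetric diester should mostly be reduced only once (unchanged 11 being recoverable), and neither stereocentre is touched.

Step 8
Reactants: 13 hydroxy ester
Product: 15 2-[(4S,5R)-5-(hydroxymethyl)-2,2-dimethyl-1,3-dioxolan-4-yl]propan-2-ol, via methyl ketone 14 (not isolated)
Conditions: MeMgBr (3.5 equiv), THF, 0 °C to rt; H2O work-up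
Reagents that add atoms: methylmagnesium bromide, C[Mg]Br
Why: Grignard addition to an ester: after deprotonation of the hydroxyl, two methyl groups add by way of the methyl ketone to give the tertiary carbinol (C11′), addition being faster than enolisation so the adjacent stereocentre should keep its configuration.

Step 9
Reactants: 15 diol
Product: 17 [(4R,5S)-2,2-dimethyl-5-{2-[(triethylsilyl)oxy]propan-2-yl}-1,3-dioxolan-4-yl]methyl trifluoromethanesulfonate, via hydroxy triflate 16 (not isolated)
Conditions: Tf2O (1.05 equiv), 2,6-lutidine, CH2Cl2, −78 °C; then TESOTf, −78 to −20 °C; used at once after cold work-up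
Reagents that add atoms: trifluoromethanesulfonic anhydride, O=S(=O)(OS(=O)(=O)C(F)(F)F)C(F)(F)F; triethylsilyl trifluoromethanesulfonate, CC[Si](CC)(CC)OS(=O)(=O)C(F)(F)F
Why: Selective O-sulfonylation followed by O-silylation: at −78 °C Tf2O should triflate only the primary hydroxyl, the hindered tertiary one then being capped by the silyl triflate in the same flask, while the strained trans ring fusion that an intramolecular displacement would require keeps the hydroxy triflate from cyclising.

Step 10
Reactants: 10 (2E,6E)-alkenyl iodide; 17 primary triflate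
Product: 20 PMB ether of the full C1′–C11′ chain carrying the 9′,10′-acetonide and the 11′-triethylsilyl ether, via alkenyllithium 18 (not isolated), via alkenylmagnesium bromide 19 (not isolated)
Conditions: t-BuLi (2 equiv per 10), Et2O, −78 °C; MgBr2·OEt2, −78 to 0 °C; CuBr·SMe2 (10 mol %), then 17, Et2O, −30 to 0 °C
Reagents that add atoms: none
Why: Copper-catalysed cross-coupling of a Grignard reagent with a primary alkyl triflate: iodine–lithium exchange and transmetalation to magnesium proceed with retention of the C6′=C7′ geometry, and the alkenyl group should displace the triflate at C8′ by SN2 without touching C9′ or C10′, the β-oxygen being harmless because it sits on the electrophile and not on the organometallic.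

Step 11
Reactants: 20 PMB ether
Product: 21 (2E,6E)-8-[(4R,5S)-2,2-dimethyl-5-{2-[(triethylsilyl)oxy]propan-2-yl}-1,3-dioxolan-4-yl]-3,7-dimethylocta-2,6-dien-1-ol
Conditions: DDQ, CH2Cl2/pH 7 buffer, 0 °C
Reagents that add atoms: none
Why: Oxidative PMB ether cleavage: DDQ abstracts hydride from the electron-rich benzylic position and water hydrolyses the oxocarbenium ion, which under buffered conditions should leave the silyl ether, the acetonide and both alkenes intact.

Step 12
Reactants: 21 allylic alcohol; 22 2,4,6-trihydroxybenzaldehyde (in excess)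
Product: 23 2,6-dihydroxy-4-alkoxybenzaldehyde carrying the protected chain of 21 on O-4
Conditions: PPh3, DIAD, THF, 0 °C to rt
Reagents that add atoms: none
Why: Mitsunobu etherification: the 4-hydroxyl, the most acidic phenol and the only one not locked in a hydrogen bond to the formyl group, should attack the alkoxyphosphonium ion of the primary allylic alcohol in SN2 fashion, with the phenol in excess to suppress double alkylation.

Step 13
Reactants: 23 2,6-dihydroxy-4-alkoxybenzaldehyde; 24 (triphenylphosphoranylidene)ketene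
Product: 26 5-hydroxy-7-alkoxycoumarin carrying the 9′,10′-acetonide and the 11′-triethylsilyl ether, via aryl phosphoranylideneacetate 25 (not isolated)
Conditions: 24 (1.05 equiv), toluene, 90 °C
Reagents that add atoms: none
Why: The acidic, hydrogen-bonded phenol protonates the ylide carbon of 24 and the phenoxide adds to the ketene carbon, forming O1–C2 and the ester-stabilised ylide 25, whose ylide carbon then attacks the neighbouring formyl carbon; the oxaphosphetane collapses with loss of Ph3P=O to form C3=C4. The closest known reaction is the coumarin synthesis from salicylaldehydes and (triphenylphosphoranylidene)ketene, an O-acylation–intramolecular Wittig cascade. The pyranone ring (O1, C2, C3, C4, C4a, C8a) closes by 6-exo-trig attack of C3 on the formyl carbon, and the ring enforces the cis C3=C4 geometry. No stereocentre is formed, and the acetal-protected C9′ and C10′ centres are remote and untouched under the neutral conditions. The step needs chemoselectivity for a single acylation: the two ortho hydroxyls are equivalent by the mirror symmetry of 23 so either closure gives 26, only a slight excess of 24 is used, the tertiary hydroxyl is silylated, and once the ring has closed no formyl group remains to drive a second olefination.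

Step 14
Reactants: 26 protected coumarin
Product: 28 5-hydroxy-7-{[(2E,6E,9R,10S)-9,10,11-trihydroxy-3,7,11-trimethyldodeca-2,6-dien-1-yl]oxy}-2H-chromen-2-one (target), via desilylated acetonide 27 (not isolated)
Conditions: 1 M aq. HCl, THF, rt
Reagents that add atoms: none
Why: Acid-catalysed hydrolysis (desilylation, then acetal hydrolysis): dilute aqueous acid should cleave the tertiary silyl ether first and then the isopropylidene acetal, breaking only Si–O and acetal C–O bonds so that C9′ and C10′ keep their configuration, while the allylic aryl ether and the trisubstituted alkenes are expected to survive at room temperature.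

**Compound list**

1 | geraniol, (2E)-3,7-dimethylocta-2,6-dien-1-ol | CC(C)=CCC/C(C)=C/CO | starting material
2 | 1-({[(2E)-3,7-dimethylocta-2,6-dien-1-yl]oxy}methyl)-4-methoxybenzene | COc1ccc(COC/C=C(\C)CCC=C(C)C)cc1 | intermediate
3 | 3-{(3E)-5-[(4-methoxybenzyl)oxy]-3-methylpent-3-en-1-yl}-2,2-dimethyloxirane (racemic) | COc1ccc(COC/C=C(\C)CCC2OC2(C)C)cc1 | intermediate
4 | (6E)-8-[(4-methoxybenzyl)oxy]-2,6-dimethyloct-6-ene-2,3-diol (racemic, not isolated) | COc1ccc(COC/C=C(\C)CCC(O)C(C)(C)O)cc1 | intermediate
5 | (4E)-6-[(4-methoxybenzyl)oxy]-4-methylhex-4-enal | COc1ccc(COC/C=C(\C)CCC=O)cc1 | intermediate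
6 | 1-methoxy-4-({[(2E)-3-methylhept-2-en-6-yn-1-yl]oxy}methyl)benzene | COc1ccc(COC/C=C(\C)CCC#C)cc1 | intermediate
7 | lithium acetylide of 6, lithium on the terminal alkyne carbon (not isolated) | COc1ccc(COC/C=C(\C)CCC#C[Li])cc1 | intermediate
8 | 1-methoxy-4-({[(2E)-3-methyloct-2-en-6-yn-1-yl]oxy}methyl)benzene | COc1ccc(COC/C=C(\C)CCC#CC)cc1 | intermediate
9 | chlorobis(cyclopentadienyl)zirconium alkenyl complex, Zr on the methyl-bearing alkene carbon of the chain of 10 and trans to C5′ (not isolated) | COc1ccc(COC/C=C(\C)CC/C=C(\C)[Zr](Cl)(C2C=CC=C2)C2C=CC=C2)cc1 | intermediate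
10 | 1-({[(2E,6E)-7-iodo-3-methylocta-2,6-dien-1-yl]oxy}methyl)-4-methoxybenzene | COc1ccc(COC/C=C(\C)CC/C=C(\C)I)cc1 | intermediate
11 | dimethyl (4S,5S)-2,2-dimethyl-1,3-dioxolane-4,5-dicarboxylate | COC(=O)[C@H]1OC(C)(C)O[C@@H]1C(=O)OC | starting material
12 | methyl (4S,5S)-5-formyl-2,2-dimethyl-1,3-dioxolane-4-carboxylate (not isolated) | COC(=O)[C@H]1OC(C)(C)O[C@@H]1C=O | intermediate
13 | methyl (4S,5R)-5-(hydroxymethyl)-2,2-dimethyl-1,3-dioxolane-4-carboxylate | COC(=O)[C@H]1OC(C)(C)O[C@@H]1CO | intermediate
14 | 1-[(4S,5R)-5-(hydroxymethyl)-2,2-dimethyl-1,3-dioxolan-4-yl]ethan-1-one (not isolated) | CC(=O)[C@H]1OC(C)(C)O[C@@H]1CO | intermediate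
15 | 2-[(4S,5R)-5-(hydroxymethyl)-2,2-dimethyl-1,3-dioxolan-4-yl]propan-2-ol | CC(C)(O)[C@H]1OC(C)(C)O[C@@H]1CO | intermediate
16 | [(4R,5S)-5-(2-hydroxypropan-2-yl)-2,2-dimethyl-1,3-dioxolan-4-yl]methyl trifluoromethanesulfonate (not isolated) | CC(C)(O)[C@H]1OC(C)(C)O[C@@H]1COS(=O)(=O)C(F)(F)F | intermediate
17 | [(4R,5S)-2,2-dimethyl-5-{2-[(triethylsilyl)oxy]propan-2-yl}-1,3-dioxolan-4-yl]methyl trifluoromethanesulfonate | CC[Si](CC)(CC)OC(C)(C)[C@H]1OC(C)(C)O[C@@H]1COS(=O)(=O)C(F)(F)F | intermediate
18 | alkenyllithium: 10 with Li in place of I, alkene geometry retained (not isolated) | COc1ccc(COC/C=C(\C)CC/C=C(\C)[Li])cc1 | intermediate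
19 | alkenylmagnesium bromide: 10 with MgBr in place of I, alkene geometry retained (not isolated) | COc1ccc(COC/C=C(\C)CC/C=C(\C)[Mg]Br)cc1 | intermediate
20 | 1-({[(2E,6E)-8-[(4R,5S)-2,2-dimethyl-5-{2-[(triethylsilyl)oxy]propan-2-yl}-1,3-dioxolan-4-yl]-3,7-dimethylocta-2,6-dien-1-yl]oxy}methyl)-4-methoxybenzene | COc1ccc(COC/C=C(\C)CC/C=C(\C)C[C@H]2OC(C)(C)O[C@@H]2C(C)(C)O[Si](CC)(CC)CC)cc1 | intermediate
21 | (2E,6E)-8-[(4R,5S)-2,2-dimethyl-5-{2-[(triethylsilyl)oxy]propan-2-yl}-1,3-dioxolan-4-yl]-3,7-dimethylocta-2,6-dien-1-ol | OC/C=C(\C)CC/C=C(\C)C[C@H]1OC(C)(C)O[C@@H]1C(C)(C)O[Si](CC)(CC)CC | intermediate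
22 | 2,4,6-trihydroxybenzaldehyde | O=Cc1c(O)cc(O)cc1O | starting material
23 | 4-{[(2E,6E)-8-[(4R,5S)-2,2-dimethyl-5-{2-[(triethylsilyl)oxy]propan-2-yl}-1,3-dioxolan-4-yl]-3,7-dimethylocta-2,6-dien-1-yl]oxy}-2,6-dihydroxybenzaldehyde | O=Cc1c(O)cc(OC/C=C(\C)CC/C=C(\C)C[C@H]2OC(C)(C)O[C@@H]2C(C)(C)O[Si](CC)(CC)CC)cc1O | intermediate
24 | (triphenylphosphoranylidene)ketene | O=C=C=P(c1ccccc1)(c1ccccc1)c1ccccc1 | starting material
25 | 2-formyl-3-hydroxy-5-(alkoxy)phenyl (triphenylphosphoranylidene)acetate, alkoxy group as in 23 (not isolated) | O=Cc1c(O)cc(OC/C=C(\C)CC/C=C(\C)C[C@H]2OC(C)(C)O[C@@H]2C(C)(C)O[Si](CC)(CC)CC)cc1OC(=O)C=P(c1ccccc1)(c1ccccc1)c1ccccc1 | intermediate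
26 | 7-{[(2E,6E)-8-[(4R,5S)-2,2-dimethyl-5-{2-[(triethylsilyl)oxy]propan-2-yl}-1,3-dioxolan-4-yl]-3,7-dimethylocta-2,6-dien-1-yl]oxy}-5-hydroxy-2H-chromen-2-one | O=c1ccc2c(O)cc(OC/C=C(\C)CC/C=C(\C)C[C@H]3OC(C)(C)O[C@@H]3C(C)(C)O[Si](CC)(CC)CC)cc2o1 | intermediate
27 | 5-hydroxy-7-{[(2E,6E)-8-[(4R,5S)-5-(2-hydroxypropan-2-yl)-2,2-dimethyl-1,3-dioxolan-4-yl]-3,7-dimethylocta-2,6-dien-1-yl]oxy}-2H-chromen-2-one (not isolated) | O=c1ccc2c(O)cc(OC/C=C(\C)CC/C=C(\C)C[C@H]3OC(C)(C)O[C@@H]3C(C)(C)O)cc2o1 | intermediate
28 | 5-hydroxy-7-{[(2E,6E,9R,10S)-9,10,11-trihydroxy-3,7,11-trimethyldodeca-2,6-dien-1-yl]oxy}-2H-chromen-2-one | C/C(=C\COc1cc(O)c2ccc(=O)oc2c1)CC/C=C(\C)C[C@@H](O)[C@H](O)C(C)(C)O | target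

**Step count**

Total steps: 14 (steps 1–6 for the alkenyl iodide, 7–9 for the triflate, 10–14 after the fragments are joined).
Longest linear sequence: 11 steps (1–6, then 10–14).

**Steps most likely to fail, with fallbacks**

Step 10. The copper-mediated sp2–sp3 substitution may be outrun by bromide displacement of the triflate, by attack of the organometallic at sulfur, or by protonation of the hindered alkenyl metal before the C7′–C8′ bond forms. The fallback sets out from diol 15 and uses a cross-electrophile coupling in place of the organometallic displacement. Appel-type iodination (I2, PPh3, imidazole) should convert only the primary hydroxyl and give 2-[(4S,5S)-5-(iodomethyl)-2,2-dimethyl-1,3-dioxolan-4-yl]propan-2-ol F1. Silylation with TESOTf and 2,6-lutidine then gives triethyl({2-[(4S,5S)-5-(iodomethyl)-2,2-dimethyl-1,3-dioxolan-4-yl]propan-2-yl}oxy)silane F2. A nickel-catalysed reductive coupling of F2 with alkenyl iodide 10 (NiI2, 4,4′-di-tert-butyl-2,2′-bipyridine, Mn powder, DMA, rt) engages the alkyl partner as a radical, which does not expel the β-oxygen, and comes back to the route at 20.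

Step 13. Acylation may not stop at one oxygen: the second ortho hydroxyl or the phenol of the product can also add the ketene ylide, and intermolecular olefination may compete if ring closure is slow. The fallback sets out from 23 and separates the two bond formations. Mono-esterification with (diethoxyphosphoryl)acetic acid (DCC, DMAP cat., CH2Cl2, 0 °C) would give 2-formyl-3-hydroxy-5-(alkoxy)phenyl (diethoxyphosphoryl)acetate F3, with the alkoxy group as in 23. An intramolecular Horner–Wadsworth–Emmons reaction under mild conditions (LiCl, DBU, MeCN) then closes the same C3=C4 bond and comes back to the route at 26.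

Step 12. Site selectivity may be lost through alkylation at an ortho hydroxyl, double alkylation or SN2′ attack on the allylic system. The fallback sets out from 21. Appel bromination (CBr4, PPh3, CH2Cl2, −20 °C) would give the allylic bromide triethyl({2-[(4S,5R)-5-[(2E,6E)-8-bromo-2,6-dimethylocta-2,6-dien-1-yl]-2,2-dimethyl-1,3-dioxolan-4-yl]propan-2-yl}oxy)silane F4. Alkylation of 22 with F4 using one equivalent of KHCO3 in DMF at rt, where only the most acidic 4-hydroxyl is ionised, comes back to the route at 23.

**Further compounds**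

F1 | step 10 | 2-[(4S,5S)-5-(iodomethyl)-2,2-dimethyl-1,3-dioxolan-4-yl]propan-2-ol | CC(C)(O)[C@H]1OC(C)(C)O[C@@H]1CI
F2 | step 10 | triethyl({2-[(4S,5S)-5-(iodomethyl)-2,2-dimethyl-1,3-dioxolan-4-yl]propan-2-yl}oxy)silane | CC[Si](CC)(CC)OC(C)(C)[C@H]1OC(C)(C)O[C@@H]1CI
F3 | step 13 | 2-formyl-3-hydroxy-5-{[(2E,6E)-8-[(4R,5S)-2,2-dimethyl-5-{2-[(triethylsilyl)oxy]propan-2-yl}-1,3-dioxolan-4-yl]-3,7-dimethylocta-2,6-dien-1-yl]oxy}phenyl (diethoxyphosphoryl)acetate | CCOP(=O)(OCC)CC(=O)Oc1cc(OC/C=C(\C)CC/C=C(\C)C[C@H]2OC(C)(C)O[C@@H]2C(C)(C)O[Si](CC)(CC)CC)cc(O)c1C=O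
F4 | step 12 | triethyl({2-[(4S,5R)-5-[(2E,6E)-8-bromo-2,6-dimethylocta-2,6-dien-1-yl]-2,2-dimethyl-1,3-dioxolan-4-yl]propan-2-yl}oxy)silane | BrC/C=C(\C)CC/C=C(\C)C[C@H]1OC(C)(C)O[C@@H]1C(C)(C)O[Si](CC)(CC)CC
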